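## Analysis of the target

The target is an unsymmetrical biisoflavone. A 7,4′-dihydroxyisoflavone (daidzein) unit and a 5,7,4′-trihydroxyisoflavone (genistein) unit are joined by a single aryl–aryl bond between C3′ of ring B of the first and C8″ of ring A of the second. Atoms of the genistein unit carry double primes, and those of its ring B triple primes. Each unit is a 4H-chromen-4-one (rings A and C) with a 3-aryl ring B; the molecule is C30H18O9 with five free phenols. There is no stereocentre. The C3′–C8″ axis has three ortho substituents (O4′–H, O7″–H and the ring oxygen O1″), none larger than oxygen. The decisive feature is that this bond is flanked on both sides by phenolic oxygens, O4′ and O7″, so the core is a 2,2′-biphenol. Sensitive groups are the electron-rich phenols (oxidation), the two pyranone rings (attack of hydroxide or thiolate at C2 and C2″ opens them) and the chelated 5″-OH, which reacts sluggishly. The synthesis is hard for three reasons: the bond is hindered, ring A of the genistein unit offers two activated positions (C6″ and C8″), and five phenols must be told apart so that only the right carbons meet.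

Assumption: the C3′–C8″ axis is taken to rotate freely at room temperature, in line with the SMILES, which gives no axial descriptor; no step has to control it.

## Retrosynthetic reasoning

13 to 12. The three methyl ethers (O7, O5″, O4‴) are removed last by Lewis-acid cleavage. Methyl is chosen because one of them (O4‴) is already present in the commercial compound 5 and because methyl ethers survive every earlier step.

12 to 11. The two phenols O4′–H and O7″–H of 12 are reconnected through a di-tert-butylsilylene unit. This gives the seven-membered dibenzo[d,f][1,3,2]dioxasilepine 11. Both oxygens are wanted as free phenols in the target, so the bridge is traceless, and the forward step is a simple fluoride opening.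

11 to 10. The C3′–C8″ bond is cut inside the seven-membered ring. It is the only bond that joins the two halves, and with the bridge in place it can be made intramolecularly. Bromine at C3′ fixes the site on ring B, and the bridge on O7″ confines the other site to an ortho carbon of ring A″. C8″ needs no handle, because its C–H bond is used directly. The forward reaction has to choose C8″ over C6″, and the methyl ether on O5″ is there to secure that.

10 to 4 and 8. The two Si–O bonds are cut. The forward reaction is a one-flask, two-stage silylation: the hindered ortho-bromophenol 4 goes on silicon first and the unhindered phenol 8 second, so the mixed bis(aryl ether) 10 forms in preference to a symmetrical one.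

8 to 7 to 5. Compound 8 needs O7″ free and O5″ capped, the reverse of the natural reactivity order. From 5 the acidic 7-OH is therefore benzylated, the chelated 5-OH is methylated in the same flask (7), and the benzyl group is removed by hydrogenolysis.

4 to 1 and 2. Ring C of 4 is cut at C4–C4a (Friedel–Crafts acylation of 1 by acid 2) and at C2 (a one-carbon unit from a formamide). The bromine is bought with 2, so the coupling handle costs no step.

## Alternatives that were turned down

Alternative 1: the textbook route cuts C3′–C8″ as an intermolecular Suzuki–Miyaura coupling. Compound 5 would be methylated to 5,7,4′-trimethoxyisoflavone A1 and iodinated at C8 to A2; compound 4 would be O-methylated and borylated to pinacol boronate A3; coupling would give pentamethyl ether A4, and fivefold demethylation the target. It was turned down for three reasons. Two steps serve only to install handles on both carbons. The bond forms bimolecularly between an iodide whose carbon lies between two oxygens (slow oxidative addition, easy protodeiodination) and an ortho-alkoxy boronate (easy protodeboronation). And at six steps it saves little over the bridged route (seven). It is kept as the fallback for the key step.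

Alternative 2: a direct dehydrogenative cross-coupling of unprotected daidzein A5 with A1 at a boron-doped diamond anode in a fluorinated alcohol would give biaryl A6 in one step, followed by demethylation. It was turned down because nothing forces C3′ to meet C8″. The ring B phenol of A5 carries the electron-poor chromenone at C1′ and is hard to oxidise, and its ring A phenol competes. Ring A of A1 is a vinylogous ester and only a moderate nucleophile, with C6 also open. The product A6 is a more electron-rich phenol than either partner and should be oxidised further. On paper it is the shortest route (three steps), but every selectivity is left to chance.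

Alternative 3: both pyranone rings are cut at C2 and C2″, leading back to the biaryl bis(deoxybenzoin) A7, which a double formylative ring closure would convert to the target in one step. It was turned down because the ketone on the phloroglucinol ring of A7 has two ortho hydroxyls. Closure through the hydroxyl next to the biaryl carbon gives the 8″-linked skeleton; closure through the less hindered one gives the 6″-linked isomer, and the latter should be favoured. In addition A7 itself needs the same hindered biaryl bond on a phloroglucinol plus two acylations, so the problem is only moved earlier, at more steps.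

Key step: step 5

## Route

Step 1
Reactants: 1 3-methoxyphenol; 2 (3-bromo-4-hydroxyphenyl)acetic acid
Product: 4 3-(3-bromo-4-hydroxyphenyl)-7-methoxy-4H-chromen-4-one, via deoxybenzoin 3 (not isolated)
Conditions: BF3·OEt2 (as solvent), 85 °C; then DMF, MsCl, 70 °C; aq. NaOAc work-up
Reagents that add atoms: N,N-dimethylformamide, CN(C)C=O
Why: Friedel–Crafts acylation of 1 by the BF3-activated acid should go ortho to the hydroxyl and para to the methoxy group, driven by the boron chelate of the ortho-hydroxy ketone. The formamide–MsCl adduct then formylates the activated methylene and the ortho-hydroxyl closes ring C (deoxybenzoin route to isoflavones); the free phenol and the aryl bromide of 2 are inert in both stages.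

Step 2
Reactants: 5 biochanin A (5,7-dihydroxy-3-(4-methoxyphenyl)-4H-chromen-4-one)
Product: 7 7-(benzyloxy)-5-methoxy-3-(4-methoxyphenyl)-4H-chromen-4-one, via benzyl ether 6 (not isolated)
Conditions: BnBr (1.0 equiv), K2CO3, DMF, rt; then MeI (excess), 60 °C
Reagents that add atoms: benzyl bromide, BrCc1ccccc1; iodomethane, CI
Why: Williamson etherification in two stages. At room temperature only the acidic, unchelated 7-OH should be alkylated; the 5-OH, hydrogen-bonded to C4=O, needs the small electrophile and heat, so one flask delivers the two groups to the two oxygens in the required order.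

Step 3
Reactants: 7 7-(benzyloxy)-5-methoxy-3-(4-methoxyphenyl)-4H-chromen-4-one
Product: 8 7-hydroxy-5-methoxy-3-(4-methoxyphenyl)-4H-chromen-4-one
Conditions: H2 (1 atm), Pd/C (palladium on carbon), EtOAc–THF, rt, stopped after one equivalent of H2
Reagents that add atoms: none
Why: Hydrogenolysis of the benzyl aryl ether is much faster than reduction of the tetrasubstituted, conjugated C2=C3 bond, and the methyl ethers are untouched.

Step 4
Reactants: 4 3-(3-bromo-4-hydroxyphenyl)-7-methoxy-4H-chromen-4-one; 8 7-hydroxy-5-methoxy-3-(4-methoxyphenyl)-4H-chromen-4-one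
Product: 10 3-{3-bromo-4-[(di-tert-butyl{[5-methoxy-3-(4-methoxyphenyl)-4-oxo-4H-chromen-7-yl]oxy}silyl)oxy]phenyl}-7-methoxy-4H-chromen-4-one, via silyl triflate 9 (not isolated)
Conditions: 4, tBu2Si(OTf)2 (1.05 equiv), 2,6-lutidine, CH2Cl2, −78 to 0 °C; then 8, Et3N, DMAP (cat.), THF, 0 to 40 °C
Reagents that add atoms: di-tert-butylsilyl bis(trifluoromethanesulfonate), CC(C)(C)[Si](OS(=O)(=O)C(F)(F)F)(OS(=O)(=O)C(F)(F)F)C(C)(C)C
Why: Stepwise O-silylation of two phenols by a silyl bis(triflate). After the first substitution the silicon carries two tert-butyl groups and an ortho-bromoaryloxy group, so a second hindered molecule of 4 should not add; the unhindered phenol 8 then displaces the remaining triflate to give the mixed silylene bis(aryl ether).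

Step 5
Reactants: 10 the silylene bis(aryl ether) of step 4
Product: 11 the 4′-O,7″-O-(di-tert-butylsilanediyl) derivative of 12, a 6,6-di-tert-butyldibenzo[d,f][1,3,2]dioxasilepine in which C3′ is bonded to C8″
Conditions: Pd(OAc)2 (10 mol %), PCy3·HBF4 (20 mol %), PivOH (30 mol %), Cs2CO3 (2 equiv), toluene, 110 °C, argon
Reagents that add atoms: none
Why: Zerovalent palladium, formed in the flask, inserts into the C3′–Br bond; bromide is exchanged for pivalate; the aryl–palladium unit, held by the O4′–Si–O7″ bridge over ring A″, cleaves the C8″–H bond by concerted metalation–deprotonation to an eight-membered diarylpalladium ring of divalent palladium; reductive elimination forms C3′–C8″. The closest known reaction type is the palladium-catalysed intramolecular direct arylation of bis(aryloxy)di-tert-butylsilanes, which gives seven-membered silicon-bridged biaryls as precursors of unsymmetrical 2,2′-biphenols. One ring is closed, the seven-membered dioxasilepine, and it is closed at the biaryl carbon–carbon bond, not at a heteroatom; the two tert-butyl groups on silicon press the two aryloxy arms together and favour the closure. No stereocentre is formed; the axis of the bridged biaryl arises as a racemate and is of no consequence once the bridge is opened. The step needs C8″ over C6″, the two carbons ortho to O7″. The methyl group on O5″ is turned away from the peri carbonyl C4″=O and lies over C6″–H, whereas C8″–H is flanked on its other side only by the ring oxygen O1″. C8″ is also the position at which 5,7-dialkoxychromenones are known to be substituted by electrophiles. The site on ring B is fixed by the bromine, and the C2–H and C2″–H bonds of the pyranones cannot be reached through the bridge.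

Step 6
Reactants: 11 the silicon-bridged biaryl of step 5
Product: 12 7-hydroxy-8-[2-hydroxy-5-(7-methoxy-4-oxo-4H-chromen-3-yl)phenyl]-5-methoxy-3-(4-methoxyphenyl)-4H-chromen-4-one
Conditions: HF·pyridine, THF, 0 °C to rt (polypropylene vessel)
Reagents that add atoms: none
Why: Fluoride cleaves both aryl–O–Si bonds (silyl ether cleavage, driven by the Si–F bond) and frees the two phenols that flank the new bond. Methyl ethers and pyranones are inert to these mildly acidic conditions.

Step 7
Reactants: 12 the biphenol of step 6
Product: 13 5,7-dihydroxy-8-[2-hydroxy-5-(7-hydroxy-4-oxo-4H-chromen-3-yl)phenyl]-3-(4-hydroxyphenyl)-4H-chromen-4-one (target)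
Conditions: BBr3 (12 equiv), CH2Cl2, −78 °C to rt; then MeOH, H2O
Reagents that add atoms: none
Why: Lewis-acid cleavage of aryl methyl ethers. The chelated 5″-OMe should fall first and the 7- and 4‴-OMe groups follow at room temperature; the chromenone rings tolerate the reagent and no base is used that could open them.

## Compound list

1 | 3-methoxyphenol | COc1cccc(O)c1 | starting material
2 | (3-bromo-4-hydroxyphenyl)acetic acid | OC(=O)Cc1ccc(O)c(Br)c1 | starting material
3 | 2-(3-bromo-4-hydroxyphenyl)-1-(2-hydroxy-4-methoxyphenyl)ethan-1-one | COc1ccc(C(=O)Cc2ccc(O)c(Br)c2)c(O)c1 | intermediate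
4 | 3-(3-bromo-4-hydroxyphenyl)-7-methoxy-4H-chromen-4-one | O=c1c(-c2ccc(O)c(Br)c2)coc2cc(OC)ccc12 | intermediate
5 | biochanin A, 5,7-dihydroxy-3-(4-methoxyphenyl)-4H-chromen-4-one | COc1ccc(cc1)-c1coc2cc(O)cc(O)c2c1=O | starting material
6 | 7-(benzyloxy)-5-hydroxy-3-(4-methoxyphenyl)-4H-chromen-4-one | COc1ccc(cc1)-c1coc2cc(OCc3ccccc3)cc(O)c2c1=O | intermediate
7 | 7-(benzyloxy)-5-methoxy-3-(4-methoxyphenyl)-4H-chromen-4-one | COc1ccc(cc1)-c1coc2cc(OCc3ccccc3)cc(OC)c2c1=O | intermediate
8 | 7-hydroxy-5-methoxy-3-(4-methoxyphenyl)-4H-chromen-4-one | COc1ccc(cc1)-c1coc2cc(O)cc(OC)c2c1=O | intermediate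
9 | [2-bromo-4-(7-methoxy-4-oxo-4H-chromen-3-yl)phenoxy]di-tert-butylsilyl trifluoromethanesulfonate | COc1ccc2c(c1)occ(-c1ccc(O[Si](OS(=O)(=O)C(F)(F)F)(C(C)(C)C)C(C)(C)C)c(Br)c1)c2=O | intermediate
10 | 3-{3-bromo-4-[(di-tert-butyl{[5-methoxy-3-(4-methoxyphenyl)-4-oxo-4H-chromen-7-yl]oxy}silyl)oxy]phenyl}-7-methoxy-4H-chromen-4-one | COc1ccc2c(c1)occ(-c1ccc(O[Si](Oc3cc(OC)c4c(c3)occ(-c3ccc(OC)cc3)c4=O)(C(C)(C)C)C(C)(C)C)c(Br)c1)c2=O | intermediate
11 | 4′-O,7″-O-(di-tert-butylsilanediyl) derivative of 12 (6,6-di-tert-butyldibenzo[d,f][1,3,2]dioxasilepine with the C3′–C8″ bond) | COc1ccc2c(c1)occ(-c1ccc3c(c1)-c1c(O[Si](O3)(C(C)(C)C)C(C)(C)C)cc(OC)c4c1occ(-c1ccc(OC)cc1)c4=O)c2=O | intermediate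
12 | 7-hydroxy-8-[2-hydroxy-5-(7-methoxy-4-oxo-4H-chromen-3-yl)phenyl]-5-methoxy-3-(4-methoxyphenyl)-4H-chromen-4-one | COc1ccc2c(c1)occ(-c1ccc(O)c(c1)-c1c(O)cc(OC)c3c1occ(-c1ccc(OC)cc1)c3=O)c2=O | intermediate
13 | 5,7-dihydroxy-8-[2-hydroxy-5-(7-hydroxy-4-oxo-4H-chromen-3-yl)phenyl]-3-(4-hydroxyphenyl)-4H-chromen-4-one | O=c1c(-c2ccc(O)c(-c3c(O)cc(O)c4c(=O)c(-c5ccc(O)cc5)coc34)c2)coc2cc(O)ccc12 | target

## Step count and risk

Total step count: 7. Longest linear sequence: 6 steps (5 to 13 through steps 2 to 7); the other branch (1 and 2 to 4) joins at step 4.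

Step 5 (key step). Most likely failure: arylation at C6″ instead of C8″, because both carbons are ortho to the bridged oxygen and the preference rests on the O5″ methyl group and on the inherent bias of the ring. Loss of the silicon bridge to carbonate at 110 °C and reductive loss of bromine are the next concerns. Fallback, setting out from 4 and 7 and coming back at 13: 4 is O-methylated (MeI, K2CO3) to 3-(3-bromo-4-methoxyphenyl)-7-methoxy-4H-chromen-4-one F1 and borylated (B2pin2, PdCl2(dppf), KOAc) to 7-methoxy-3-[4-methoxy-3-(4,4,5,5-tetramethyl-1,3,2-dioxaborolan-2-yl)phenyl]-4H-chromen-4-one F2. 7 is iodinated at C8 (N-iodosuccinimide, cat. CF3CO2H, MeCN) to 7-(benzyloxy)-8-iodo-5-methoxy-3-(4-methoxyphenyl)-4H-chromen-4-one F3. Intermolecular Suzuki–Miyaura coupling of F2 and F3 (Pd(OAc)2, SPhos, K3PO4, toluene–water) should give 7-(benzyloxy)-5-methoxy-8-[2-methoxy-5-(7-methoxy-4-oxo-4H-chromen-3-yl)phenyl]-3-(4-methoxyphenyl)-4H-chromen-4-one F4, and BBr3 cleaves its four methyl ethers and the benzyl ether to 13. Here the site on ring A″ is fixed by the iodine and no longer by a C–H selectivity.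

Step 4. Most likely failure: scrambling at silicon, that is, double substitution by 4 in the first stage, or hydrolysis of the intermediate triflate to a silanol before 8 has reacted. Fallback, setting out from 4 and coming back at 10: 4 is silylated with tBu2SiHCl (imidazole, DMF) to the isolable hydrosilyl ether 3-{3-bromo-4-[(di-tert-butylsilyl)oxy]phenyl}-7-methoxy-4H-chromen-4-one F5. The Si–H bond is brominated (N-bromosuccinimide, CH2Cl2, 0 °C) to 3-{3-bromo-4-[(bromodi-tert-butylsilyl)oxy]phenyl}-7-methoxy-4H-chromen-4-one F6, which is treated with 8 and imidazole to give 10. The two Si–O bonds are then made in separate operations, the first at a silicon centre that can react only once.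

Step 1. Most likely failure: acylation of 1 para to the hydroxyl instead of ortho, which cannot close to a chromenone and lowers the throughput of the one-flask sequence. Fallback, setting out from 2 and coming back at 4: 2 is condensed with resorcinol (Oc1cccc(O)c1; BF3·OEt2, 85 °C), whose acylation at C4 is unambiguous, to 2-(3-bromo-4-hydroxyphenyl)-1-(2,4-dihydroxyphenyl)ethan-1-one F7. Ring closure (DMF, MsCl, BF3·OEt2) gives 3-(3-bromo-4-hydroxyphenyl)-7-hydroxy-4H-chromen-4-one F8. The more acidic 7-OH is then methylated selectively (MeI, 1.0 equiv, K2CO3, 1.0 equiv, acetone, rt) to 4.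

Step 3. Most likely failure: over-reduction, in which the C2=C3 bond of the isoflavone is saturated to the isoflavanone while the benzyl group is removed. Fallback, setting out from 5 and coming back at 8: the benzyl group is replaced by allyl, which is removed without hydrogen. 5 is allylated (allyl bromide, K2CO3, DMF, rt) to 5-hydroxy-3-(4-methoxyphenyl)-7-(prop-2-en-1-yloxy)-4H-chromen-4-one F9 and methylated in the same flask (MeI, 60 °C) to 5-methoxy-3-(4-methoxyphenyl)-7-(prop-2-en-1-yloxy)-4H-chromen-4-one F10. The allyl group is then transferred to morpholine with Pd(PPh3)4 (THF, rt) to give 8.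

## Further compounds

F1 | step 5 | 3-(3-bromo-4-methoxyphenyl)-7-methoxy-4H-chromen-4-one | COc1ccc2c(c1)occ(-c1ccc(OC)c(Br)c1)c2=O
F2 | step 5 | 7-methoxy-3-[4-methoxy-3-(4,4,5,5-tetramethyl-1,3,2-dioxaborolan-2-yl)phenyl]-4H-chromen-4-one | COc1ccc2c(c1)occ(-c1ccc(OC)c(c1)B1OC(C)(C)C(C)(C)O1)c2=O
F3 | step 5 | 7-(benzyloxy)-8-iodo-5-methoxy-3-(4-methoxyphenyl)-4H-chromen-4-one | COc1ccc(cc1)-c1coc2c(I)c(OCc3ccccc3)cc(OC)c2c1=O
F4 | step 5 | 7-(benzyloxy)-5-methoxy-8-[2-methoxy-5-(7-methoxy-4-oxo-4H-chromen-3-yl)phenyl]-3-(4-methoxyphenyl)-4H-chromen-4-one | COc1ccc2c(c1)occ(-c1ccc(OC)c(c1)-c1c(OCc3ccccc3)cc(OC)c3c1occ(-c1ccc(OC)cc1)c3=O)c2=O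
F5 | step 4 | 3-{3-bromo-4-[(di-tert-butylsilyl)oxy]phenyl}-7-methoxy-4H-chromen-4-one | COc1ccc2c(c1)occ(-c1ccc(O[SiH](C(C)(C)C)C(C)(C)C)c(Br)c1)c2=O
F6 | step 4 | 3-{3-bromo-4-[(bromodi-tert-butylsilyl)oxy]phenyl}-7-methoxy-4H-chromen-4-one | COc1ccc2c(c1)occ(-c1ccc(O[Si](Br)(C(C)(C)C)C(C)(C)C)c(Br)c1)c2=O
F7 | step 1 | 2-(3-bromo-4-hydroxyphenyl)-1-(2,4-dihydroxyphenyl)ethan-1-one | Oc1ccc(C(=O)Cc2ccc(O)c(Br)c2)c(O)c1
F8 | step 1 | 3-(3-bromo-4-hydroxyphenyl)-7-hydroxy-4H-chromen-4-one | O=c1c(-c2ccc(O)c(Br)c2)coc2cc(O)ccc12
F9 | step 3 | 5-hydroxy-3-(4-methoxyphenyl)-7-(prop-2-en-1-yloxy)-4H-chromen-4-one | COc1ccc(cc1)-c1coc2cc(OCC=C)cc(O)c2c1=O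
F10 | step 3 | 5-methoxy-3-(4-methoxyphenyl)-7-(prop-2-en-1-yloxy)-4H-chromen-4-one | COc1ccc(cc1)-c1coc2cc(OCC=C)cc(OC)c2c1=O
A1 | alternative 1 | 5,7-dimethoxy-3-(4-methoxyphenyl)-4H-chromen-4-one | COc1ccc(cc1)-c1coc2cc(OC)cc(OC)c2c1=O
A2 | alternative 1 | 8-iodo-5,7-dimethoxy-3-(4-methoxyphenyl)-4H-chromen-4-one | COc1ccc(cc1)-c1coc2c(I)c(OC)cc(OC)c2c1=O
A3 | alternative 1 | 7-methoxy-3-[4-methoxy-3-(4,4,5,5-tetramethyl-1,3,2-dioxaborolan-2-yl)phenyl]-4H-chromen-4-one | COc1ccc2c(c1)occ(-c1ccc(OC)c(c1)B1OC(C)(C)C(C)(C)O1)c2=O
A4 | alternative 1 | 5,7-dimethoxy-8-[2-methoxy-5-(7-methoxy-4-oxo-4H-chromen-3-yl)phenyl]-3-(4-methoxyphenyl)-4H-chromen-4-one | COc1ccc2c(c1)occ(-c1ccc(OC)c(c1)-c1c(OC)cc(OC)c3c1occ(-c1ccc(OC)cc1)c3=O)c2=O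
A5 | alternative 2 | daidzein, 7-hydroxy-3-(4-hydroxyphenyl)-4H-chromen-4-one | O=c1c(-c2ccc(O)cc2)coc2cc(O)ccc12
A6 | alternative 2 | 8-[2-hydroxy-5-(7-hydroxy-4-oxo-4H-chromen-3-yl)phenyl]-5,7-dimethoxy-3-(4-methoxyphenyl)-4H-chromen-4-one | O=c1c(-c2ccc(O)c(-c3c(OC)cc(OC)c4c(=O)c(-c5ccc(OC)cc5)coc34)c2)coc2cc(O)ccc12
A7 | alternative 3 | 1-(2,4-dihydroxyphenyl)-2-{4-hydroxy-3-[2,4,6-trihydroxy-3-((4-hydroxyphenyl)acetyl)phenyl]phenyl}ethan-1-one | O=C(Cc1ccc(O)c(c1)-c1c(O)cc(O)c(C(=O)Cc2ccc(O)cc2)c1O)c1ccc(O)cc1O
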